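**Retrosynthetic overview**
- The C8 ester is made last, by acylating the C8 alcohol with preformed (S)-2-methylglycidic acid.
- The ten-membered ring is closed at C8–C9. A 1,3-diacetoxy-2-(methoxycarbonyl)allyl unit (a masked 2-formylacrylate) is turned by palladium/InI into a C9 acyl-anion-type nucleophile that adds to the C8 aldehyde. This one step gives the C9 acetate, the C8 alcohol and the C1=C10 alkene.
- The C6–C7 bond and the lactone come from a zinc Barbier addition of 3-(bromomethyl)furan-2(5H)-one (butenolide β-carbon as nucleophile) to an epoxy aldehyde, followed by translactonization.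
- The epoxide comes from Sharpless epoxidation of a nerol-derived Z-allylic alcohol; C9/C10/C14 come from methyl propiolate.
- Ring order: oxirane, then α-methylene butyrolactone, then carbocycle.

Assumption: the SMILES is taken literally (cis-4,5-epoxide, 4R,5S,6S,7R,8S,9R,2'S, C2 and C9 cis on C1=C10). Germacrane numbering of the target is used for atom labels. Compounds 7–12 and 16–19 are carried as C1 epimer mixtures, since C1 becomes sp2 in step 11; the enol-acetate geometry is likewise inconsequential.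

**Route**

Step 1
Reactants: 1 nerol
Product: 2 neryl tert-butyldimethylsilyl ether
Conditions: TBSCl, imidazole, CH2Cl2, 0 °C to rt
Reagents that add atoms: tert-butyldimethylsilyl chloride, CC(C)(C)[Si](C)(C)Cl
Why: Routine silylation of the primary allylic alcohol masks C6–OH through the Lewis-acid and acylation steps; no stereocentre is involved.

Step 2
Reactants: 2 neryl tert-butyldimethylsilyl ether
Product: 4 (4Z)-6-[(tert-butyldimethylsilyl)oxy]-4-methylhex-4-enal, via ozonide 3 (not isolated)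
Conditions: O3 (1.0 equiv, titrated), CH2Cl2/pyridine, −78 °C; then Me2S, −78 °C to rt
Reagents that add atoms: ozone, [O-][O+]=O
Why: Chemoselective ozonolysis with reductive work-up cleaves the distal trisubstituted alkene, which is more electron-rich and less hindered than the one carrying the allylic silyloxy group, and leaves the Z-alkene intact.

Step 3
Reactants: 4 (4Z)-6-[(tert-butyldimethylsilyl)oxy]-4-methylhex-4-enal; 5 methyl propiolate
Product: 7 methyl (2Z)-2-{(4Z)-6-[(tert-butyldimethylsilyl)oxy]-1-hydroxy-4-methylhex-4-en-1-yl}-3-iodoprop-2-enoate, via iodomagnesium allenolate 6 (not isolated)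
Conditions: MgI2 (1.2 equiv), CH2Cl2, 0 °C to rt
Reagents that add atoms: magnesium iodide, I[Mg]I
Why: Iodo-Baylis–Hillman reaction, in which iodide adds to the propiolate and the resulting allenolate undergoes aldol addition to the aldehyde to give the (Z)-β-iodo adduct; the new C1 carbinol is racemic and is erased later.

Step 4
Reactants: 7 methyl (2Z)-2-{(4Z)-6-[(tert-butyldimethylsilyl)oxy]-1-hydroxy-4-methylhex-4-en-1-yl}-3-iodoprop-2-enoate
Product: 9 methyl (2Z)-3-acetoxy-2-{(4Z)-1-acetoxy-6-[(tert-butyldimethylsilyl)oxy]-4-methylhex-4-en-1-yl}prop-2-enoate, via iodo allylic acetate 8 (not isolated)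
Conditions: Ac2O, pyridine, DMAP (cat.), CH2Cl2, 0 °C; concentrate; then CsOAc (3 equiv), DABCO (20 mol %), MeCN, 40 °C
Reagents that add atoms: acetic anhydride, CC(=O)OC(C)=O; cesium acetate, [Cs+].CC(=O)[O-]
Why: O-acetylation, then addition–elimination (vinylic substitution) of the β-iodoacrylate by acetate under DABCO nucleophilic catalysis with retention; any acylal isomer formed by SN2′ scrambling ionizes to the same allyl complex in step 11.

Step 5
Reactants: 9 methyl (2Z)-3-acetoxy-2-{(4Z)-1-acetoxy-6-[(tert-butyldimethylsilyl)oxy]-4-methylhex-4-en-1-yl}prop-2-enoate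
Product: 10 methyl (2Z)-3-acetoxy-2-[(4Z)-1-acetoxy-6-hydroxy-4-methylhex-4-en-1-yl]prop-2-enoate
Conditions: HF·pyridine, pyridine, THF, 0 °C to rt
Reagents that add atoms: none
Why: Buffered fluoride desilylation frees the Z-allylic alcohol without cleaving the acetate or enol acetate.

Step 6
Reactants: 10 methyl (2Z)-3-acetoxy-2-[(4Z)-1-acetoxy-6-hydroxy-4-methylhex-4-en-1-yl]prop-2-enoate
Product: 11 methyl (2Z)-3-acetoxy-2-{1-acetoxy-3-[(2R,3S)-3-(hydroxymethyl)-2-methyloxiran-2-yl]propyl}prop-2-enoate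
Conditions: Ti(OiPr)4 (10 mol %), L-(+)-diethyl tartrate (13 mol %), t-BuOOH, 4 Å sieves, CH2Cl2, −20 °C
Reagents that add atoms: tert-butyl hydroperoxide, CC(C)(C)OO
Why: Sharpless asymmetric epoxidation; as with nerol, the L-(+)-tartrate catalyst gives the (2S,3R)-epoxy alcohol, which sets C4 (R) and C5 (S) as a cis-epoxide, and the electron-poor enol-acetate alkene is inert.

Step 7
Reactants: 11 methyl (2Z)-3-acetoxy-2-{1-acetoxy-3-[(2R,3S)-3-(hydroxymethyl)-2-methyloxiran-2-yl]propyl}prop-2-enoate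
Product: 12 methyl (2Z)-3-acetoxy-2-{1-acetoxy-3-[(2R,3R)-3-formyl-2-methyloxiran-2-yl]propyl}prop-2-enoate
Conditions: Dess–Martin periodinane, NaHCO3, CH2Cl2, 0 °C
Reagents that add atoms: none
Why: Buffered Dess–Martin oxidation gives the epoxy aldehyde without epimerization; the descriptor at C5 changes only because of CIP priorities.

Step 8
Reactants: 13 3-methylfuran-2(5H)-one
Product: 14 3-(bromomethyl)furan-2(5H)-one
Conditions: NBS, AIBN (cat.), PhCF3, 85 °C
Reagents that add atoms: N-bromosuccinimide, O=C1CCC(=O)N1Br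
Why: Wohl–Ziegler bromination of the allylic methyl group gives the known butenolide allyl bromide.

Step 9
Reactants: 12 methyl (2Z)-3-acetoxy-2-{1-acetoxy-3-[(2R,3R)-3-formyl-2-methyloxiran-2-yl]propyl}prop-2-enoate; 14 3-(bromomethyl)furan-2(5H)-one
Product: 17 methyl (2Z)-3-acetoxy-2-(1-acetoxy-3-{(2R,3S)-3-[(2S,3R)-3-(hydroxymethyl)-4-methylidene-5-oxooxolan-2-yl]-2-methyloxiran-2-yl}propyl)prop-2-enoate, via allylzinc bromide 15 (not isolated), via Barbier adduct 16 (not isolated)
Conditions: Zn dust, THF/sat. aq NH4Cl, 0 °C; extract; then DBU (10 mol %), CH2Cl2, 0 °C to rt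
Reagents that add atoms: none
Why: Barbier 2-(alkoxycarbonyl)allylation in which the butenolide β-carbon (a homoenolate equivalent) attacks the aldehyde through a chair transition state; the ring-locked allyl geometry gives the anti C6/C7 adduct, Felkin–Anh attack anti to the epoxide C–O bond sets C6 (S) and hence C7 (R), and base-catalysed translactonization then gives the trans 6,12-lactone.

Step 10
Reactants: 17 methyl (2Z)-3-acetoxy-2-(1-acetoxy-3-{(2R,3S)-3-[(2S,3R)-3-(hydroxymethyl)-4-methylidene-5-oxooxolan-2-yl]-2-methyloxiran-2-yl}propyl)prop-2-enoate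
Product: 18 methyl (2Z)-3-acetoxy-2-(1-acetoxy-3-{(2R,3S)-3-[(2S,3S)-3-formyl-4-methylidene-5-oxooxolan-2-yl]-2-methyloxiran-2-yl}propyl)prop-2-enoate
Conditions: Dess–Martin periodinane, NaHCO3, CH2Cl2, 0 °C; used crude
Reagents that add atoms: none
Why: Neutral Dess–Martin oxidation of the primary alcohol gives the C8 aldehyde without base-induced epimerization or β-elimination at C7 (the trans arrangement is also the thermodynamic one).

Step 11
Reactants: 18 methyl (2Z)-3-acetoxy-2-(1-acetoxy-3-{(2R,3S)-3-[(2S,3S)-3-formyl-4-methylidene-5-oxooxolan-2-yl]-2-methyloxiran-2-yl}propyl)prop-2-enoate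
Product: 20 methyl (1(10)E,4R,5S,6S,7R,8S,9R)-9-acetoxy-4,5-epoxy-8-hydroxygermacra-1(10),11(13)-dien-12,6-olid-14-oate, via γ-acetoxyallylindium 19 (not isolated)
Conditions: Pd(PPh3)4 (10 mol %), InI (2 equiv), THF (0.003 M, slow addition of 18), 25 °C; pH 7 buffer
Reagents that add atoms: none
Why: Proposed new method: zerovalent palladium ionizes the C1 acetate (assisted by the acetoxy donor at C9) to a 1-acetoxy-2-(methoxycarbonyl)allyl complex, InI reduces it to allylindium 19 with indium on C1 and the push–pull enol acetate retained, and C9, now an acyl-anion-type carbon, adds to the C8 aldehyde through a six-membered In–O–C8–C9–C10–C1 transition state; ten- over eight-membered ring formation and the stabilized enol acetate direct attack through C9, Felkin–Anh approach anti to the C7–C11 bond is expected to set C8 (S), the enol acetate with acetoxy trans to C1 in a chair with C7 equatorial is expected to give the 8,9-anti product (C9 R), and ring closure places C2 cis to C9 on the new C1=C10 bond; the closest known reactions are the palladium/InI umpolung allylation of aldehydes with allylic acetates and the α-acyloxyallylation of aldehydes with 3-halopropenyl esters or allyl gem-dicarboxylates.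

Step 12
Reactants: 21 (R)-2-methylglycidol
Product: 22 (2S)-2-methyloxirane-2-carboxylic acid
Conditions: RuCl3·xH2O (2 mol %), NaIO4 (2.5 equiv), MeCN/EtOAc/H2O, 0 °C to rt; used crude
Reagents that add atoms: water, O
Why: Ruthenium tetroxide oxidation of the primary alcohol to the acid leaves the quaternary epoxide centre untouched; the descriptor changes from R to S only because of CIP priorities.

Step 13
Reactants: 20 methyl (1(10)E,4R,5S,6S,7R,8S,9R)-9-acetoxy-4,5-epoxy-8-hydroxygermacra-1(10),11(13)-dien-12,6-olid-14-oate; 22 (2S)-2-methyloxirane-2-carboxylic acid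
Product: 24 methyl (1(10)E,4R,5S,6S,7R,8S,9R)-9-acetoxy-4,5-epoxy-8-{[(2S)-2-methyloxirane-2-carbonyl]oxy}germacra-1(10),11(13)-dien-12,6-olid-14-oate (target), via Yamaguchi mixed anhydride 23 (not isolated)
Conditions: 22, 2,4,6-trichlorobenzoyl chloride, Et3N, THF, 0 °C; then 20, DMAP, toluene, rt
Reagents that add atoms: none
Why: Yamaguchi esterification acylates the hindered C8 alcohol by DMAP acyl transfer faster than the neighbouring acetate can migrate, and no stereocentre is touched.

**Compound list**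
1 | nerol, (2Z)-3,7-dimethylocta-2,6-dien-1-ol | CC(C)=CCC/C(C)=C\CO | starting material
2 | neryl tert-butyldimethylsilyl ether | CC(C)=CCC/C(C)=C\CO[Si](C)(C)C(C)(C)C | intermediate
3 | ozonide, 3-{(3Z)-5-[(tert-butyldimethylsilyl)oxy]-3-methylpent-3-en-1-yl}-5,5-dimethyl-1,2,4-trioxolane | CC1(C)OOC(CC/C(C)=C\CO[Si](C)(C)C(C)(C)C)O1 | intermediate (not isolated)
4 | (4Z)-6-[(tert-butyldimethylsilyl)oxy]-4-methylhex-4-enal | O=CCC/C(C)=C\CO[Si](C)(C)C(C)(C)C | intermediate
5 | methyl propiolate | C#CC(=O)OC | starting material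
6 | iodomagnesium 3-iodo-1-methoxypropa-1,2-dien-1-olate | COC(O[Mg]I)=C=CI | intermediate (not isolated)
7 | methyl (2Z)-2-{(4Z)-6-[(tert-butyldimethylsilyl)oxy]-1-hydroxy-4-methylhex-4-en-1-yl}-3-iodoprop-2-enoate (racemic carbinol) | COC(=O)/C(=C\I)C(O)CC/C(C)=C\CO[Si](C)(C)C(C)(C)C | intermediate
8 | methyl (2Z)-2-{(4Z)-1-acetoxy-6-[(tert-butyldimethylsilyl)oxy]-4-methylhex-4-en-1-yl}-3-iodoprop-2-enoate | COC(=O)/C(=C\I)C(OC(C)=O)CC/C(C)=C\CO[Si](C)(C)C(C)(C)C | intermediate (not isolated)
9 | methyl (2Z)-3-acetoxy-2-{(4Z)-1-acetoxy-6-[(tert-butyldimethylsilyl)oxy]-4-methylhex-4-en-1-yl}prop-2-enoate | COC(=O)/C(=C\OC(C)=O)C(OC(C)=O)CC/C(C)=C\CO[Si](C)(C)C(C)(C)C | intermediate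
10 | methyl (2Z)-3-acetoxy-2-[(4Z)-1-acetoxy-6-hydroxy-4-methylhex-4-en-1-yl]prop-2-enoate | COC(=O)/C(=C\OC(C)=O)C(OC(C)=O)CC/C(C)=C\CO | intermediate
11 | methyl (2Z)-3-acetoxy-2-{1-acetoxy-3-[(2R,3S)-3-(hydroxymethyl)-2-methyloxiran-2-yl]propyl}prop-2-enoate | COC(=O)/C(=C\OC(C)=O)C(OC(C)=O)CC[C@@]1(C)O[C@H]1CO | intermediate
12 | methyl (2Z)-3-acetoxy-2-{1-acetoxy-3-[(2R,3R)-3-formyl-2-methyloxiran-2-yl]propyl}prop-2-enoate | COC(=O)/C(=C\OC(C)=O)C(OC(C)=O)CC[C@@]1(C)O[C@H]1C=O | intermediate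
13 | 3-methylfuran-2(5H)-one | CC1=CCOC1=O | starting material
14 | 3-(bromomethyl)furan-2(5H)-one | BrCC1=CCOC1=O | intermediate
15 | [(2-oxo-2,5-dihydrofuran-3-yl)methyl]zinc bromide | Br[Zn]CC1=CCOC1=O | intermediate (not isolated)
16 | methyl (2Z)-3-acetoxy-2-[1-acetoxy-3-((2R,3S)-3-{(S)-hydroxy[(3R)-4-methylidene-5-oxooxolan-3-yl]methyl}-2-methyloxiran-2-yl)propyl]prop-2-enoate | C=C1C(=O)OC[C@@H]1[C@H](O)[C@@H]1O[C@]1(C)CCC(OC(C)=O)/C(=C/OC(C)=O)C(=O)OC | intermediate (not isolated)
17 | methyl (2Z)-3-acetoxy-2-(1-acetoxy-3-{(2R,3S)-3-[(2S,3R)-3-(hydroxymethyl)-4-methylidene-5-oxooxolan-2-yl]-2-methyloxiran-2-yl}propyl)prop-2-enoate | C=C1C(=O)O[C@@H]([C@H]1CO)[C@@H]1O[C@]1(C)CCC(OC(C)=O)/C(=C/OC(C)=O)C(=O)OC | intermediate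
18 | methyl (2Z)-3-acetoxy-2-(1-acetoxy-3-{(2R,3S)-3-[(2S,3S)-3-formyl-4-methylidene-5-oxooxolan-2-yl]-2-methyloxiran-2-yl}propyl)prop-2-enoate | C=C1C(=O)O[C@@H]([C@H]1C=O)[C@@H]1O[C@]1(C)CCC(OC(C)=O)/C(=C/OC(C)=O)C(=O)OC | intermediate
19 | γ-acetoxyallylindium acetate iodide from 18 (indium on C1, enol acetate at C9=C10) | C=C1C(=O)O[C@@H]([C@H]1C=O)[C@@H]1O[C@]1(C)CCC([In](I)OC(C)=O)/C(=C/OC(C)=O)C(=O)OC | intermediate (not isolated)
20 | methyl (1(10)E,4R,5S,6S,7R,8S,9R)-9-acetoxy-4,5-epoxy-8-hydroxygermacra-1(10),11(13)-dien-12,6-olid-14-oate | C=C1C(=O)O[C@H]2[C@H]1[C@H](O)[C@H](OC(C)=O)/C(C(=O)OC)=C\CC[C@@]1(C)O[C@@H]21 | intermediate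
21 | (R)-2-methylglycidol, [(2R)-2-methyloxiran-2-yl]methanol | OC[C@]1(C)CO1 | starting material
22 | (2S)-2-methyloxirane-2-carboxylic acid | OC(=O)[C@]1(C)CO1 | intermediate
23 | (2S)-2-methyloxirane-2-carboxylic 2,4,6-trichlorobenzoic anhydride | O=C(OC(=O)[C@]1(C)CO1)c1c(Cl)cc(Cl)cc1Cl | intermediate (not isolated)
24 | methyl (1(10)E,4R,5S,6S,7R,8S,9R)-9-acetoxy-4,5-epoxy-8-{[(2S)-2-methyloxirane-2-carbonyl]oxy}germacra-1(10),11(13)-dien-12,6-olid-14-oate | C=C1C(=O)O[C@H]2[C@H]1[C@H](OC(=O)[C@]1(C)CO1)[C@H](OC(C)=O)/C(C(=O)OC)=C\CC[C@@]1(C)O[C@@H]21 | target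

**Step count and risks**

Total: 13 steps. Longest linear sequence: 11 steps from nerol (steps 1–7, 9, 10, 11, 13).

Most likely to fail, in order:

Step 11 (ring closure). The risks are attack through C1 instead of C9 (eight-membered ring), the wrong C8/C9 diastereomer from an unpredicted macrocyclic transition state, acetate migration from O9 to O8, and a second ionization of the product's allylic acetate. Fallback, setting out from 17 and returning at 24: DMAP-catalysed methanolysis of the enol acetate with loss of the C1 acetate gives the hydroxy formyl-enoate F1, and Dess–Martin oxidation gives the dialdehyde F2. CrCl2 with Et3SiCl then effects a reductive cross-pinacol-type ring closure: the conjugated aldehyde is reduced and O-silylated to the γ-silyloxyallylchromium F3, which adds through C9 to the C8 aldehyde to give the macrocyclic 9-O-triethylsilyl 8-alcohol F4. Yamaguchi acylation with 22 gives the glycidate silyl ether F5, HF·pyridine gives the 9-alcohol F6, and Ac2O/pyridine gives 24.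

Step 4 (enol acetate by vinylic substitution). Acetate may be too weak a nucleophile, or may give mixtures by SN2′ scrambling. Fallback, setting out from 4 and returning at 9: aldol addition of the lithium enolate of methyl acetate gives the β-hydroxy ester F7. Double deprotonation with LDA and C-formylation with methyl formate gives the formyl enol F8, which is quenched in the same flask with Ac2O to give 9 (as an E/Z mixture, equally usable).

Step 9 (Barbier addition and translactonization). The epoxy aldehyde is fragile, the Felkin/anti selectivity may be modest, and the translactonization equilibrium may not favour 17. Fallback, setting out from 12 and returning at 18, so that step 10 is skipped: dye-sensitized photooxygenation of 3-methylfuran-2-carboxylic acid F9 in methanol gives 5-hydroxy-3-methylfuran-2(5H)-one F10, and acid-catalysed acetalization in the same pot gives 5-methoxy-3-methylfuran-2(5H)-one F11. Wohl–Ziegler bromination gives 3-(bromomethyl)-5-methoxyfuran-2(5H)-one F12 (racemic, used in excess). Zinc Barbier addition to 12 through the allylzinc bromide F13 gives the pseudo-ester adduct F14, whose DBU-catalysed translactonization is irreversible because the released hemiacetal collapses to the C8 aldehyde 18.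

Further compounds
F1 | step 11 | methyl 2-formyl-5-{(2R,3S)-3-[(2S,3R)-3-(hydroxymethyl)-4-methylidene-5-oxooxolan-2-yl]-2-methyloxiran-2-yl}pent-2-enoate (E/Z mixture) | C=C1C(=O)O[C@@H]([C@H]1CO)[C@@H]1O[C@]1(C)CCC=C(C=O)C(=O)OC
F2 | step 11 | methyl 2-formyl-5-{(2R,3S)-3-[(2S,3S)-3-formyl-4-methylidene-5-oxooxolan-2-yl]-2-methyloxiran-2-yl}pent-2-enoate (E/Z mixture) | C=C1C(=O)O[C@@H]([C@H]1C=O)[C@@H]1O[C@]1(C)CCC=C(C=O)C(=O)OC
F3 | step 11 | γ-(triethylsilyloxy)allylchromium dichloride from F2 (chromium on C1, silyl enol ether at C9=C10) | C=C1C(=O)O[C@@H]([C@H]1C=O)[C@@H]1O[C@]1(C)CCC([Cr](Cl)Cl)C(=CO[Si](CC)(CC)CC)C(=O)OC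
F4 | step 11 | methyl (1(10)E)-4,5-epoxy-8-hydroxy-9-[(triethylsilyl)oxy]germacra-1(10),11(13)-dien-12,6-olid-14-oate, configuration as in 20 | C=C1C(=O)O[C@H]2[C@H]1[C@H](O)[C@H](O[Si](CC)(CC)CC)/C(C(=O)OC)=C\CC[C@@]1(C)O[C@@H]21
F5 | step 11 | 8-O-[(2S)-2-methyloxirane-2-carbonyl] derivative of F4 | C=C1C(=O)O[C@H]2[C@H]1[C@H](OC(=O)[C@]1(C)CO1)[C@H](O[Si](CC)(CC)CC)/C(C(=O)OC)=C\CC[C@@]1(C)O[C@@H]21
F6 | step 11 | 9-O-deacetyl target, methyl (1(10)E)-4,5-epoxy-9-hydroxy-8-{[(2S)-2-methyloxirane-2-carbonyl]oxy}germacra-1(10),11(13)-dien-12,6-olid-14-oate | C=C1C(=O)O[C@H]2[C@H]1[C@H](OC(=O)[C@]1(C)CO1)[C@H](O)/C(C(=O)OC)=C\CC[C@@]1(C)O[C@@H]21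
F7 | step 4 | methyl (6Z)-8-[(tert-butyldimethylsilyl)oxy]-3-hydroxy-6-methyloct-6-enoate (racemic) | COC(=O)CC(O)CC/C(C)=C\CO[Si](C)(C)C(C)(C)C
F8 | step 4 | methyl (6Z)-8-[(tert-butyldimethylsilyl)oxy]-3-hydroxy-2-(hydroxymethylidene)-6-methyloct-6-enoate | COC(=O)C(=CO)C(O)CC/C(C)=C\CO[Si](C)(C)C(C)(C)C
F9 | step 9 | 3-methylfuran-2-carboxylic acid | Cc1ccoc1C(=O)O
F10 | step 9 | 5-hydroxy-3-methylfuran-2(5H)-one (racemic) | CC1=CC(O)OC1=O
F11 | step 9 | 5-methoxy-3-methylfuran-2(5H)-one (racemic) | CC1=CC(OC)OC1=O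
F12 | step 9 | 3-(bromomethyl)-5-methoxyfuran-2(5H)-one (racemic) | BrCC1=CC(OC)OC1=O
F13 | step 9 | [(5-methoxy-2-oxo-2,5-dihydrofuran-3-yl)methyl]zinc bromide | Br[Zn]CC1=CC(OC)OC1=O
F14 | step 9 | methyl (2Z)-3-acetoxy-2-[1-acetoxy-3-((2R,3S)-3-{(S)-hydroxy[(3S)-2-methoxy-4-methylidene-5-oxooxolan-3-yl]methyl}-2-methyloxiran-2-yl)propyl]prop-2-enoate (acetal carbon unassigned) | C=C1C(=O)OC(OC)[C@@H]1[C@H](O)[C@@H]1O[C@]1(C)CCC(OC(C)=O)/C(=C/OC(C)=O)C(=O)OC
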